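Retrosynthesis: the six benzyl ethers, the acetate and the cyclic carbonate come off last. Ring C of the upper unit is then cut at C4a–C4 and at C2–C3 in one operation (retro oxa-Povarov), giving an O-aryl O-pivaloyl acetal and the (E)-enol acetate of the complete lower unit. The enol acetate goes back by Baeyer–Villiger and Heck steps to a 6-bromo flavan-3,4-diol, and this by cis-hydroxylation and conjugate arylation to a 6-bromochromone.
Enabling feature: in the upper unit O1, its ortho carbon C4a (para to the 7-oxygen of ring A) and C2 form a 2-oxonia-diene C4a=C8a–O1(+)=C2. C3=C4 is a styrene whose C4 cation is stabilised by the ortho (O7) and para (O1) oxygens of ring A of the lower unit, so the acetoxy-bearing C3 is the nucleophilic end.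
Forward order: ring C of the lower unit (chromone, flavanone, all-cis 3,4-diol), then the C6 side chain, then union of the halves with closure of ring C of the upper unit, then two deprotections.
Stereochemistry: lower C2 comes from a ligand-controlled conjugate addition, lower C3 is relayed from C2 in a trivalent-iodine hydroxylation, and lower C4 from hydride attack anti to the 3-OH. Upper C2 is set by a chiral counter-anion; upper C3 and C4 follow from the E alkene and the endo aryl orientation (2,3-trans-3,4-trans).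

Key step: step 13

Assumption: the sense of induction of the two chiral catalysts (steps 4 and 13) is taken as written; both are available in either antipode, and the antipode that gives the drawn configuration is the one meant.

Step 1
Reactants: 1 1-(2,3,4-trihydroxyphenyl)ethan-1-one (gallacetophenone)
Product: 2 1-[3,4-bis(benzyloxy)-2-hydroxyphenyl]ethan-1-one
Conditions: BnBr (2.1 equiv), K2CO3, DMF, rt
Reagents that add atoms: benzyl bromide, BrCc1ccccc1
Why: Williamson etherification; the 2-OH is hydrogen-bonded to the ketone and least nucleophilic, so the 3- and 4-OH groups should be benzylated selectively.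

Step 2
Reactants: 2 1-[3,4-bis(benzyloxy)-2-hydroxyphenyl]ethan-1-one
Product: 3 1-[3,4-bis(benzyloxy)-5-bromo-2-hydroxyphenyl]ethan-1-one
Conditions: NBS, MeCN, 0 °C
Reagents that add atoms: N-bromosuccinimide, O=C1CCC(=O)N1Br
Why: Electrophilic aromatic bromination; C5 is para to the free phenol, ortho to an ether oxygen and meta to the acetyl group, so all directing effects converge on it.

Step 3
Reactants: 3 1-[3,4-bis(benzyloxy)-5-bromo-2-hydroxyphenyl]ethan-1-one
Product: 5 7,8-bis(benzyloxy)-6-bromo-4H-chromen-4-one, via enaminone 4 (not isolated)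
Conditions: Me2NCH(OMe)2, toluene, 100 °C; then conc. HCl, CH2Cl2, rt
Reagents that add atoms: N,N-dimethylformamide dimethyl acetal, COC(OC)N(C)C
Why: Enaminone formation at the methyl ketone followed by acid-promoted addition–elimination of the phenol with loss of dimethylamine is the standard chromone synthesis.

Step 4
Reactants: 5 7,8-bis(benzyloxy)-6-bromo-4H-chromen-4-one; 6 [4-(benzyloxy)phenyl]boronic acid
Product: 7 (2S)-7,8-bis(benzyloxy)-2-[4-(benzyloxy)phenyl]-6-bromo-2,3-dihydro-4H-chromen-4-one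
Conditions: Pd(OCOCF3)2 (5 mol %), (R)-4-tert-butyl-2-(pyridin-2-yl)-4,5-dihydrooxazole (6 mol %), NH4PF6, H2O, ClCH2CH2Cl, 60 °C
Reagents that add atoms: none
Why: Enantioselective conjugate addition of an arylboronic acid to a chromone under divalent palladium with a pyridine–oxazoline ligand; the ligand selects the face of C2, the non-basic medium avoids ring-opening racemisation, and divalent palladium should leave the C–Br bond untouched.

Step 5
Reactants: 7 (2S)-7,8-bis(benzyloxy)-2-[4-(benzyloxy)phenyl]-6-bromo-2,3-dihydro-4H-chromen-4-one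
Product: 8 (2R,3S)-7,8-bis(benzyloxy)-2-[4-(benzyloxy)phenyl]-6-bromo-4,4-dimethoxy-3,4-dihydro-2H-chromen-3-ol (2,3-cis)
Conditions: PhI(OAc)2, KOH, MeOH, 0 °C to rt
Reagents that add atoms: methanol, CO
Why: Trivalent-iodine α-hydroxylation of a ketone in methanolic hydroxide; the enolate is iodinated trans to the 2-aryl group, methoxide adds to C4, the C4 alkoxide displaces iodobenzene with inversion to a 3,4-epoxide, and methoxide opens it at C4, which places the 3-OH cis to the 2-aryl group.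

Step 6
Reactants: 8 (2R,3S)-7,8-bis(benzyloxy)-2-[4-(benzyloxy)phenyl]-6-bromo-4,4-dimethoxy-3,4-dihydro-2H-chromen-3-ol
Product: 10 (2R,3R,4R)-7,8-bis(benzyloxy)-2-[4-(benzyloxy)phenyl]-6-bromo-3,4-dihydro-2H-chromene-3,4-diol (all-cis), via cis-3-hydroxyflavanone 9 (not isolated)
Conditions: 1 M HCl, acetone, 0 °C; then NaBH4, THF/MeOH, −20 °C
Reagents that add atoms: water, O
Why: Mild hydrolysis of the benzylic ketal and immediate borohydride reduction of the cis-α-hydroxy ketone; with the 2-aryl group equatorial and the 3-OH axial, hydride should attack C4 anti to the 3-OH and give the 3,4-cis (all-cis) diol.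

Step 7
Reactants: 10 (2R,3R,4R)-7,8-bis(benzyloxy)-2-[4-(benzyloxy)phenyl]-6-bromo-3,4-dihydro-2H-chromene-3,4-diol; 11 but-3-en-2-one
Product: 12 (E)-4-[(2R,3R,4R)-7,8-bis(benzyloxy)-2-[4-(benzyloxy)phenyl]-3,4-dihydroxy-3,4-dihydro-2H-chromen-6-yl]but-3-en-2-one
Conditions: Pd(OAc)2, P(o-tolyl)3, Et3N, DMF, 100 °C
Reagents that add atoms: none
Why: Heck reaction of the aryl bromide with an enone; syn insertion and syn β-hydride elimination give the E alkene, and the tertiary amine base leaves the free diol alone.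

Step 8
Reactants: 12 (E)-4-[(2R,3R,4R)-7,8-bis(benzyloxy)-2-[4-(benzyloxy)phenyl]-3,4-dihydroxy-3,4-dihydro-2H-chromen-6-yl]but-3-en-2-one
Product: 13 (2R,3S,4R)-7,8-bis(benzyloxy)-2-[4-(benzyloxy)phenyl]-6-[(E)-3-oxobut-1-en-1-yl]chromane-3,4-diyl carbonate (all-cis; the C3 descriptor changes by ligand priority only)
Conditions: 1,1'-carbonyldiimidazole, THF, rt
Reagents that add atoms: 1,1'-carbonyldiimidazole, O=C(n1ccnc1)n1ccnc1
Why: Cyclic carbonate formation on a cis-1,2-diol; the electron-poor temporary ring protects both hydroxyls and makes the benzylic C4–O bond harder to ionise under acid.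

Step 9
Reactants: 13 (2R,3S,4R)-7,8-bis(benzyloxy)-2-[4-(benzyloxy)phenyl]-6-[(E)-3-oxobut-1-en-1-yl]chromane-3,4-diyl carbonate
Product: 14 (E)-2-[(2R,3S,4R)-7,8-bis(benzyloxy)-2-[4-(benzyloxy)phenyl]-3,4-(carbonyldioxy)chroman-6-yl]ethenyl acetate
Conditions: mCPBA, Na2HPO4, CH2Cl2, 0 °C to rt
Reagents that add atoms: 3-chloroperoxybenzoic acid, OOC(=O)c1cccc(Cl)c1
Why: Baeyer–Villiger oxidation of a conjugated methyl ketone; the alkenyl group migrates in preference to methyl with retention of the E geometry, and buffer with near-stoichiometric peracid should limit epoxidation of the enol acetate.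

Step 10
Reactants: 15 2,3-dihydroxybenzaldehyde
Product: 16 2,3-bis(benzyloxy)benzaldehyde
Conditions: BnBr, K2CO3, DMF, rt
Reagents that add atoms: benzyl bromide, BrCc1ccccc1
Why: Williamson etherification of both phenols.

Step 11
Reactants: 16 2,3-bis(benzyloxy)benzaldehyde
Product: 18 2,3-bis(benzyloxy)phenol, via aryl formate 17 (not isolated)
Conditions: mCPBA, CH2Cl2, rt; then Et3N (cat.), MeOH, rt
Reagents that add atoms: 3-chloroperoxybenzoic acid, OOC(=O)c1cccc(Cl)c1
Why: Dakin-type Baeyer–Villiger oxidation; the electron-rich ortho-alkoxy aryl group migrates to give the formate, which is methanolysed to the phenol.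

Step 12
Reactants: 19 4-(benzyloxy)benzaldehyde; 18 2,3-bis(benzyloxy)phenol
Product: 21 [2,3-bis(benzyloxy)phenoxy][4-(benzyloxy)phenyl]methyl 2,2-dimethylpropanoate (racemic acetal), via chloro ester 20 (not isolated)
Conditions: t-BuCOCl, ZnCl2 (cat.), CH2Cl2, 0 °C; then sodium salt of 18 (NaH, THF), −20 °C to rt
Reagents that add atoms: pivaloyl chloride, CC(C)(C)C(Cl)=O
Why: ZnCl2-catalysed addition of an acyl chloride across an aromatic aldehyde gives the α-chloroalkyl ester, and O-alkylation of the phenoxide by it (acyloxyalkylation) gives the O-aryl O-acyl acetal; the hindered pivaloyl group resists acyl transfer.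

Step 13
Reactants: 14 (E)-2-[(2R,3S,4R)-7,8-bis(benzyloxy)-2-[4-(benzyloxy)phenyl]-3,4-(carbonyldioxy)chroman-6-yl]ethenyl acetate; 21 [2,3-bis(benzyloxy)phenoxy][4-(benzyloxy)phenyl]methyl 2,2-dimethylpropanoate
Product: 22 (2R,3S,4R)-6-[(2S,3R,4R)-3-acetoxy-7,8-bis(benzyloxy)-2-[4-(benzyloxy)phenyl]chroman-4-yl]-7,8-bis(benzyloxy)-2-[4-(benzyloxy)phenyl]chromane-3,4-diyl carbonate (upper unit 2,3-trans-3,4-trans, lower unit all-cis)
Conditions: 21 (1.2 equiv), (S,S)-imidodiphosphorimidate Brønsted acid (5 mol %; BINOL-derived, 3,3'-bis[3,5-bis(trifluoromethyl)phenyl], N-SO2CF3), 5 Å MS, CHCl3, −60 °C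
Reagents that add atoms: none
Why: Proposed new method: the confined chiral acid protonates the pivalate of 21, which ionises (the carboxylate is by far the better leaving group and the aryloxy oxygen the better donor) to the E aryl oxocarbenium ion C4a=C8a–O1(+)=C2 paired with the chiral anion; enol acetate 14 attacks C2 through its acetoxy-bearing carbon C3 because the ortho and para oxygens of ring A of the lower unit stabilise the benzylic cation at C4, and C4a (ortho to O1, para to the 7-benzyloxy group) then closes on that cation with loss of the proton that returns the acid. The closest known reaction types are the Lewis-acid-promoted oxa-Povarov reaction of aryl oxocarbenium ions with styrenes and the enantioselective Prins and oxa-Pictet–Spengler reactions of oxocarbenium ions under imidodiphosphorimidate catalysis. Ring C of the upper unit closes in the inverse-electron-demand polar [4+2] mode (4π 2-oxonia-diene plus 2π alkene, stepwise), its second bond being a six-membered intramolecular Friedel–Crafts alkylation (6-exo-trig on the quinone-methide-like cation). C2 is set by the chiral anion, which shields one face of the oxocarbenium ion; C3 follows from the E geometry of 14 with the acetoxy group exo (2,3-trans); C4 follows from the endo placement of the lower-unit aryl group, reinforced by closure with that group pseudo-equatorial and anti to the participating 3-acetoxy group (3,4-trans, 2,4-cis). The step needs regioselectivity (C3 and not C4 as the nucleophilic carbon, secured because acetoxy is a much weaker donor than the trioxygenated aryl ring), chemoselective ionisation of 21 beside the benzylic C4–O bond of the lower unit (secured by the electron-poor cyclic carbonate and the low temperature) and catalyst control (the lower-unit stereocentres are too remote to compete, and a minor diastereomer would be separable).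

Step 14
Reactants: 22 (2R,3S,4R)-6-[(2S,3R,4R)-3-acetoxy-7,8-bis(benzyloxy)-2-[4-(benzyloxy)phenyl]chroman-4-yl]-7,8-bis(benzyloxy)-2-[4-(benzyloxy)phenyl]chromane-3,4-diyl carbonate
Product: 23 (2R,3R,4R)-6-[(2S,3R,4R)-7,8-bis(benzyloxy)-2-[4-(benzyloxy)phenyl]-3-hydroxychroman-4-yl]-7,8-bis(benzyloxy)-2-[4-(benzyloxy)phenyl]chromane-3,4-diol
Conditions: K2CO3 (cat.), MeOH/THF, rt
Reagents that add atoms: none
Why: Base-catalysed transesterification removes the acetate and the cyclic carbonate together; with all phenols benzylated no quinone methide can form, so no stereocentre should be disturbed.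

Step 15
Reactants: 23 (2R,3R,4R)-6-[(2S,3R,4R)-7,8-bis(benzyloxy)-2-[4-(benzyloxy)phenyl]-3-hydroxychroman-4-yl]-7,8-bis(benzyloxy)-2-[4-(benzyloxy)phenyl]chromane-3,4-diol
Product: 24 (2R,3R,4R)-6-[(2S,3R,4S)-3,7,8-trihydroxy-2-(4-hydroxyphenyl)chroman-4-yl]-2-(4-hydroxyphenyl)chromane-3,4,7,8-tetrol (target; the C4 descriptor of the upper unit changes from R to S by ligand priority only)
Conditions: H2 (1 atm), Pd(OH)2/C, THF/MeOH, rt; filtration under argon
Reagents that add atoms: none
Why: Hydrogenolysis of six aryl benzyl ethers; under neutral conditions these should cleave much faster than the benzylic C–O bonds of the pyran rings and the 4-OH.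

Compound list
1 | 1-(2,3,4-trihydroxyphenyl)ethan-1-one | CC(=O)c1ccc(O)c(O)c1O | starting material
2 | 1-[3,4-bis(benzyloxy)-2-hydroxyphenyl]ethan-1-one | CC(=O)c1ccc(OCc2ccccc2)c(OCc2ccccc2)c1O | intermediate
3 | 1-[3,4-bis(benzyloxy)-5-bromo-2-hydroxyphenyl]ethan-1-one | CC(=O)c1cc(Br)c(OCc2ccccc2)c(OCc2ccccc2)c1O | intermediate
4 | (E)-1-[3,4-bis(benzyloxy)-5-bromo-2-hydroxyphenyl]-3-(dimethylamino)prop-2-en-1-one | CN(C)/C=C/C(=O)c1cc(Br)c(OCc2ccccc2)c(OCc2ccccc2)c1O | intermediate
5 | 7,8-bis(benzyloxy)-6-bromo-4H-chromen-4-one | O=c1ccoc2c(OCc3ccccc3)c(OCc3ccccc3)c(Br)cc12 | intermediate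
6 | [4-(benzyloxy)phenyl]boronic acid | OB(O)c1ccc(OCc2ccccc2)cc1 | starting material
7 | (2S)-7,8-bis(benzyloxy)-2-[4-(benzyloxy)phenyl]-6-bromo-2,3-dihydro-4H-chromen-4-one | c1ccccc1COc1ccc(cc1)[C@H]1Oc2c(cc(Br)c(OCc3ccccc3)c2OCc2ccccc2)C(=O)C1 | intermediate
8 | (2R,3S)-7,8-bis(benzyloxy)-2-[4-(benzyloxy)phenyl]-6-bromo-4,4-dimethoxy-3,4-dihydro-2H-chromen-3-ol | c1ccccc1COc1ccc(cc1)[C@H]1Oc2c(cc(Br)c(OCc3ccccc3)c2OCc2ccccc2)C(OC)(OC)[C@H]1O | intermediate
9 | (2R,3S)-7,8-bis(benzyloxy)-2-[4-(benzyloxy)phenyl]-6-bromo-3-hydroxy-2,3-dihydro-4H-chromen-4-one | c1ccccc1COc1ccc(cc1)[C@H]1Oc2c(cc(Br)c(OCc3ccccc3)c2OCc2ccccc2)C(=O)[C@H]1O | intermediate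
10 | (2R,3R,4R)-7,8-bis(benzyloxy)-2-[4-(benzyloxy)phenyl]-6-bromo-3,4-dihydro-2H-chromene-3,4-diol | c1ccccc1COc1ccc(cc1)[C@H]1Oc2c(cc(Br)c(OCc3ccccc3)c2OCc2ccccc2)[C@@H](O)[C@H]1O | intermediate
11 | but-3-en-2-one | CC(=O)C=C | starting material
12 | (E)-4-[(2R,3R,4R)-7,8-bis(benzyloxy)-2-[4-(benzyloxy)phenyl]-3,4-dihydroxy-3,4-dihydro-2H-chromen-6-yl]but-3-en-2-one | c1ccccc1COc1ccc(cc1)[C@H]1Oc2c(cc(/C=C/C(C)=O)c(OCc3ccccc3)c2OCc2ccccc2)[C@@H](O)[C@H]1O | intermediate
13 | (2R,3S,4R)-7,8-bis(benzyloxy)-2-[4-(benzyloxy)phenyl]-6-[(E)-3-oxobut-1-en-1-yl]chromane-3,4-diyl carbonate | c1ccccc1COc1ccc(cc1)[C@H]1Oc2c(cc(/C=C/C(C)=O)c(OCc3ccccc3)c2OCc2ccccc2)[C@@H](OC(=O)O4)[C@H]14 | intermediate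
14 | (E)-2-[(2R,3S,4R)-7,8-bis(benzyloxy)-2-[4-(benzyloxy)phenyl]-3,4-(carbonyldioxy)chroman-6-yl]ethenyl acetate | c1ccccc1COc1ccc(cc1)[C@H]1Oc2c(cc(/C=C/OC(C)=O)c(OCc3ccccc3)c2OCc2ccccc2)[C@@H](OC(=O)O4)[C@H]14 | intermediate
15 | 2,3-dihydroxybenzaldehyde | O=Cc1cccc(O)c1O | starting material
16 | 2,3-bis(benzyloxy)benzaldehyde | O=Cc1cccc(OCc2ccccc2)c1OCc1ccccc1 | intermediate
17 | 2,3-bis(benzyloxy)phenyl formate | O=COc1cccc(OCc2ccccc2)c1OCc1ccccc1 | intermediate
18 | 2,3-bis(benzyloxy)phenol | Oc1cccc(OCc2ccccc2)c1OCc1ccccc1 | intermediate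
19 | 4-(benzyloxy)benzaldehyde | O=Cc1ccc(OCc2ccccc2)cc1 | starting material
20 | [4-(benzyloxy)phenyl](chloro)methyl 2,2-dimethylpropanoate | CC(C)(C)C(=O)OC(Cl)c1ccc(OCc2ccccc2)cc1 | intermediate
21 | [2,3-bis(benzyloxy)phenoxy][4-(benzyloxy)phenyl]methyl 2,2-dimethylpropanoate (racemic) | CC(C)(C)C(=O)OC(Oc1cccc(OCc2ccccc2)c1OCc1ccccc1)c1ccc(OCc2ccccc2)cc1 | intermediate
22 | (2R,3S,4R)-6-[(2S,3R,4R)-3-acetoxy-7,8-bis(benzyloxy)-2-[4-(benzyloxy)phenyl]chroman-4-yl]-7,8-bis(benzyloxy)-2-[4-(benzyloxy)phenyl]chromane-3,4-diyl carbonate | c1ccccc1COc1ccc(cc1)[C@H]1Oc2c(cc([C@H]5c6ccc(OCc7ccccc7)c(OCc7ccccc7)c6O[C@@H](c6ccc(OCc7ccccc7)cc6)[C@@H]5OC(C)=O)c(OCc3ccccc3)c2OCc2ccccc2)[C@@H](OC(=O)O4)[C@H]14 | intermediate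
23 | (2R,3R,4R)-6-[(2S,3R,4R)-7,8-bis(benzyloxy)-2-[4-(benzyloxy)phenyl]-3-hydroxychroman-4-yl]-7,8-bis(benzyloxy)-2-[4-(benzyloxy)phenyl]chromane-3,4-diol | c1ccccc1COc1ccc(cc1)[C@H]1Oc2c(cc([C@H]5c6ccc(OCc7ccccc7)c(OCc7ccccc7)c6O[C@@H](c6ccc(OCc7ccccc7)cc6)[C@@H]5O)c(OCc3ccccc3)c2OCc2ccccc2)[C@@H](O)[C@H]1O | intermediate
24 | (2R,3R,4R)-6-[(2S,3R,4S)-3,7,8-trihydroxy-2-(4-hydroxyphenyl)chroman-4-yl]-2-(4-hydroxyphenyl)chromane-3,4,7,8-tetrol | Oc1ccc([C@H]2Oc3c(cc([C@H]4c5ccc(O)c(O)c5O[C@@H](c5ccc(O)cc5)[C@@H]4O)c(O)c3O)[C@@H](O)[C@H]2O)cc1 | target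

Total step count: 15. Longest linear sequence: 12 steps (steps 1 to 9, then 13 to 15); steps 10 to 12 form the three-step side branch.

Steps most likely to fail

Step 13 (the step that carries the label). The chiral counter-anion may fail to control the face of the oxocarbenium ion, the acid may turn over poorly, or the benzylic carbonate of the lower unit may ionise in competition. The fallback gives up catalyst control and uses known chemistry: setting out from 14 and 21, the union is run as a Lewis-acid-promoted oxa-Povarov reaction with stoichiometric SnCl4 in CH2Cl2 at −78 °C. The all-trans upper ring should then form in both absolute senses. Because the lower unit is a single enantiomer, the two products are diastereomers: 22 and its isomer with the antipodal upper unit, (2R,3S,4R)-6-[(2R,3S,4S)-3-acetoxy-7,8-bis(benzyloxy)-2-[4-(benzyloxy)phenyl]chroman-4-yl]-7,8-bis(benzyloxy)-2-[4-(benzyloxy)phenyl]chromane-3,4-diyl carbonate F1. They are separated by chromatography and the route is rejoined at 22.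

Step 5. In methanolic hydroxide the flavanone enolate may open by expulsion of the ring phenoxide (retro-oxa-Michael) before it is trapped by trivalent iodine, which would erode the configuration at C2 and the yield. The fallback delivers hydride to C3 in place of oxygen and avoids any free enolate; it sets out from 7 and comes back at 10, bypassing steps 5 and 6.
- Soft enolisation (t-BuMe2SiOSO2CF3, Et3N, CH2Cl2, 0 °C) gives the silyl enol ether (2S)-7,8-bis(benzyloxy)-2-[4-(benzyloxy)phenyl]-6-bromo-4-[(tert-butyldimethylsilyl)oxy]-2H-chromene F2.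
- Hydroboration–oxidation (BH3·THF; then NaBO3·4H2O) anti to the 2-aryl group gives the 2,3-trans-3,4-trans alcohol (2R,3R,4R)-7,8-bis(benzyloxy)-2-[4-(benzyloxy)phenyl]-6-bromo-4-[(tert-butyldimethylsilyl)oxy]chroman-3-ol F3.
- Oxidation with 1,1,1-triacetoxy-1,1-dihydro-1,2-benziodoxol-3(1H)-one (NaHCO3, CH2Cl2) gives the ketone (2R,4R)-7,8-bis(benzyloxy)-2-[4-(benzyloxy)phenyl]-6-bromo-4-[(tert-butyldimethylsilyl)oxy]chroman-3-one F4.
- LiBH(s-Bu)3 (THF, −78 °C) should attack anti to both the 2-aryl and the 4-silyloxy groups and give the all-cis alcohol (2R,3S,4R)-7,8-bis(benzyloxy)-2-[4-(benzyloxy)phenyl]-6-bromo-4-[(tert-butyldimethylsilyl)oxy]chroman-3-ol F5.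
- Bu4NF (THF, 0 °C) then gives 10.

Step 12. The phenoxide may attack the acyl group of the chloro ester, the electron-rich ring may be alkylated at carbon, or the acetal may ionise during isolation. The fallback makes the acyloxy acetal by reduction of an ester instead of by alkylation, setting out from 18.
- Acylation with 4-(benzyloxy)benzoyl chloride (Et3N, DMAP, CH2Cl2) gives the aryl ester 2,3-bis(benzyloxy)phenyl 4-(benzyloxy)benzoate F6.
- Reduction with i-Bu2AlH (CH2Cl2, −78 °C) and in situ acetylation of the aluminium hemiacetal (Ac2O, pyridine, DMAP) gives [2,3-bis(benzyloxy)phenoxy][4-(benzyloxy)phenyl]methyl acetate F7.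
- F7 ionises to the same oxocarbenium ion and replaces 21 under the conditions of step 13, so the route is rejoined at 22.

Further compounds
F1 | step 13 | (2R,3S,4R)-6-[(2R,3S,4S)-3-acetoxy-7,8-bis(benzyloxy)-2-[4-(benzyloxy)phenyl]chroman-4-yl]-7,8-bis(benzyloxy)-2-[4-(benzyloxy)phenyl]chromane-3,4-diyl carbonate | c1ccccc1COc1ccc(cc1)[C@H]1Oc2c(cc([C@@H]5c6ccc(OCc7ccccc7)c(OCc7ccccc7)c6O[C@H](c6ccc(OCc7ccccc7)cc6)[C@H]5OC(C)=O)c(OCc3ccccc3)c2OCc2ccccc2)[C@@H](OC(=O)O4)[C@H]14
F2 | step 5 | (2S)-7,8-bis(benzyloxy)-2-[4-(benzyloxy)phenyl]-6-bromo-4-[(tert-butyldimethylsilyl)oxy]-2H-chromene | c1ccccc1COc1ccc(cc1)[C@H]1Oc2c(cc(Br)c(OCc3ccccc3)c2OCc2ccccc2)C(O[Si](C)(C)C(C)(C)C)=C1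
F3 | step 5 | (2R,3R,4R)-7,8-bis(benzyloxy)-2-[4-(benzyloxy)phenyl]-6-bromo-4-[(tert-butyldimethylsilyl)oxy]chroman-3-ol | c1ccccc1COc1ccc(cc1)[C@H]1Oc2c(cc(Br)c(OCc3ccccc3)c2OCc2ccccc2)[C@@H](O[Si](C)(C)C(C)(C)C)[C@@H]1O
F4 | step 5 | (2R,4R)-7,8-bis(benzyloxy)-2-[4-(benzyloxy)phenyl]-6-bromo-4-[(tert-butyldimethylsilyl)oxy]chroman-3-one | c1ccccc1COc1ccc(cc1)[C@H]1Oc2c(cc(Br)c(OCc3ccccc3)c2OCc2ccccc2)[C@@H](O[Si](C)(C)C(C)(C)C)C1=O
F5 | step 5 | (2R,3S,4R)-7,8-bis(benzyloxy)-2-[4-(benzyloxy)phenyl]-6-bromo-4-[(tert-butyldimethylsilyl)oxy]chroman-3-ol | c1ccccc1COc1ccc(cc1)[C@H]1Oc2c(cc(Br)c(OCc3ccccc3)c2OCc2ccccc2)[C@@H](O[Si](C)(C)C(C)(C)C)[C@H]1O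
F6 | step 12 | 2,3-bis(benzyloxy)phenyl 4-(benzyloxy)benzoate | O=C(Oc1cccc(OCc2ccccc2)c1OCc1ccccc1)c1ccc(OCc2ccccc2)cc1
F7 | step 12 | [2,3-bis(benzyloxy)phenoxy][4-(benzyloxy)phenyl]methyl acetate | CC(=O)OC(Oc1cccc(OCc2ccccc2)c1OCc1ccccc1)c1ccc(OCc2ccccc2)cc1
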